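**Retrosynthetic overview**
1. Feature: central ring B is a phloroglucinol whose C2 and C4 each carry an outer phloroglucinol ring (A, C) through C1'. In each outer ring the oxygen on C2' is a sulfate, the oxygens on C4' and C6' are free hydroxyls and C3'/C5' carry hydrogen, so the plan rests on telling the C2' oxygen from the otherwise equivalent C6' oxygen.
2. Last disconnection: the two C2'O–S bonds, back to a bis-phenol in which C2'–OH is the only free hydroxyl (C6' as silyl ether, C4' and the three ring B oxygens as benzyl ethers).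
3. Key disconnection: in ring A and in ring C the bonds C1'–C2' and C5'–C6' are cut together. This returns ring B with two silyloxyethynyl arms (alkyne carbons = C1' and C6') and two molecules of 3-benzyloxycyclobutenone (= C2'–C3'–C4'–C5', its carbonyl oxygen becoming the C2' hydroxyl).
4. The bis(silyl ynol ether) goes back through a diyne and a dialdehyde to phloroglucinol; the cyclobutenone goes back to 3-ethoxycyclobutenone.
5. Ring order: ring B is bought; rings A and C are formed together in step 6 by twofold vinylketene–ynol ether benzannulation; no ring is made afterwards.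

Key step: step 6

Remark on stereochemistry: the target SMILES defines no configuration at the two hindered aryl–aryl axes and the molecule has no stereocentre, so no axis is controlled and rotamer mixtures of the crowded intermediates are carried through.
Remark on the sulfates: every sulfate monoester is named and drawn as the neutral hydrogen sulfate, as in the target SMILES, although it is handled as its pyridinium or tetrabutylammonium salt until the final cation exchange.

**Route**

Step 1
Reactants: 1 phloroglucinol; 2 N,N-dimethylformamide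
Product: 4 2,4,6-trihydroxybenzene-1,3-dicarbaldehyde, via bis(iminium) dichloride 3 (not isolated)
Conditions: POCl3 (2.4 equiv), DMF (2.4 equiv), 1,4-dioxane, 0 °C → rt; then H2O, 0 °C → rt
Reagents that add atoms: N,N-dimethylformamide (2), CN(C)C=O; water, O
Why: Vilsmeier–Haack formylation, in which the chloroiminium ion made from DMF and POCl3 substitutes two of the three equivalent, strongly activated ring carbons of phloroglucinol, the two iminium groups of 3 deactivate the last position at this stoichiometry, and water hydrolyses 3 to the dialdehyde.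

Step 2
Reactants: 4 2,4,6-trihydroxybenzene-1,3-dicarbaldehyde; 5 benzyl bromide
Product: 6 2,4,6-tris(benzyloxy)benzene-1,3-dicarbaldehyde
Conditions: BnBr (3.6 equiv), K2CO3 (4.5 equiv), DMF, 60 °C
Reagents that add atoms: benzyl bromide (5), BrCc1ccccc1
Why: Williamson ether synthesis, in which the two formyl groups make all three phenols acidic and the ring carbon poorly nucleophilic, so that carbonate in DMF should alkylate on oxygen, the warm bath being needed for the hydrogen-bonded hydroxyls next to the aldehydes.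

Step 3
Reactants: 6 2,4,6-tris(benzyloxy)benzene-1,3-dicarbaldehyde; 7 dimethyl (1-diazo-2-oxopropyl)phosphonate
Product: 8 1,3,5-tris(benzyloxy)-2,4-diethynylbenzene
Conditions: 7 (3 equiv), K2CO3 (4 equiv), MeOH–THF, 0 °C → rt
Reagents that add atoms: dimethyl (1-diazo-2-oxopropyl)phosphonate (7), CC(=O)C(=[N+]=[N-])P(=O)(OC)OC
Why: Ohira–Bestmann modification of the Seyferth–Gilbert homologation, which converts non-enolisable aryl aldehydes into terminal alkynes under mild carbonate/methanol conditions that leave benzyl ethers untouched.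

Step 4
Reactants: 8 1,3,5-tris(benzyloxy)-2,4-diethynylbenzene; 9 tert-butyl hydroperoxide; 10 triisopropylsilyl trifluoromethanesulfonate
Product: 13 1,3,5-tris(benzyloxy)-2,4-bis[(triisopropylsilyloxy)ethynyl]benzene, via dilithium bis(acetylide) 11 (not isolated), via dilithium bis(ynolate) 12 (not isolated)
Conditions: n-BuLi (2.05 equiv), THF, −78 °C; LiOOt-Bu [from anhydrous t-BuOOH (2.4 equiv) and LiN(SiMe3)2 (2.4 equiv)], −78 → 0 °C; i-Pr3SiOTf (2.6 equiv), −78 → 0 °C
Reagents that add atoms: tert-butyl hydroperoxide (9), CC(C)(C)OO; triisopropylsilyl trifluoromethanesulfonate (10), CC(C)[Si](OS(=O)(=O)C(F)(F)F)(C(C)C)C(C)C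
Why: acetylide-to-ynolate oxidation by oxygen transfer from lithium tert-butyl peroxide followed by O-silylation is the standard preparation of triisopropylsilyl ynol ethers from aryl acetylenes, and the bulky silyl triflate should silylate the ynolate on oxygen and not on carbon.

Step 5
Reactants: 14 3-ethoxycyclobut-2-en-1-one; 15 benzyl alcohol
Product: 16 3-(benzyloxy)cyclobut-2-en-1-one
Conditions: BnOH (1.5 equiv), pyridinium p-toluenesulfonate (5 mol %), PhMe, 5 Å MS, 40 °C, reduced pressure
Reagents that add atoms: benzyl alcohol (15), OCc1ccccc1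
Why: acid-catalysed alkoxy exchange of a vinylogous ester by conjugate addition of benzyl alcohol and loss of ethanol, the addition–elimination at the β-carbon that 3-alkoxyenones and squarate esters undergo, pulled to the benzyl ether by removal of the volatile ethanol.

Step 6
Reactants: 13 1,3,5-tris(benzyloxy)-2,4-bis[(triisopropylsilyloxy)ethynyl]benzene; 16 3-(benzyloxy)cyclobut-2-en-1-one (two molecules)
Product: 25 1,3,5-tris(benzyloxy)-2,4-bis[4-(benzyloxy)-2-hydroxy-6-(triisopropylsilyloxy)phenyl]benzene, via vinylketene 17 (not isolated), via first vinylcyclobutenone adduct 18 (not isolated), via first dienylketene 19 (not isolated), via first cyclohexadienone 20 (not isolated), via monophenol 21 (not isolated), via second vinylcyclobutenone adduct 22 (not isolated), via second dienylketene 23 (not isolated), via second cyclohexadienone 24 (not isolated)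
Conditions: 16 (3 equiv, added in three portions), PhMe (0.1 M), 110 °C, sealed tube
Reagents that add atoms: none
Why: Thermal 4π electrocyclic opening of 16 gives vinylketene 17, whose ketene carbon is attacked by the aryl-bearing carbon of one silyloxyalkyne arm in a regioselective [2+2] cycloaddition (C1'–C2' and C5'–C6' formed) to give 4-vinylcyclobutenone 18, 4π opening of 18 gives dienylketene 19, 6π electrocyclisation (re-forming the bond that becomes C2'–C3') gives dienone 20, which tautomerises to phenol 21, and the second arm repeats the sequence through 22, 23 and 24 to 25. This is the Danheiser benzannulation with a silyloxyalkyne as ketenophile, the known route to 2-substituted resorcinol monosilyl ethers, applied here twice on one arene. Rings A and C are each closed by a thermal disrotatory 6π electrocyclisation of a dienylketene and not by a coupling, so the two tetra-ortho-oxygenated aryl–aryl bonds are simply the C–C bonds that already join ring B to its alkynes. No stereocentre is created, since the transient sp3 carbon of 18 and 22 is lost on ring opening and the axes are left uncontrolled. The step needs the aryl-bearing alkyne carbon, not the silyloxy-bearing one, to bond to the ketene carbonyl carbon, and the oxygen lone pair of the silyl ynol ether polarises the triple bond in exactly that sense, so the ketene oxygen becomes the lone free hydroxyl at C2' next to the axis while C6' stays silylated and C4' benzylated. The two ortho benzyloxy groups of ring B crowd only a linear alkyne that projects clear of them, and the reaction is an addition in which all atoms of 13 and of two molecules of 16 end in 25.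

Step 7
Reactants: 25 1,3,5-tris(benzyloxy)-2,4-bis[4-(benzyloxy)-2-hydroxy-6-(triisopropylsilyloxy)phenyl]benzene; 26 sulfur trioxide–pyridine complex
Product: 27 1,3,5-tris(benzyloxy)-2,4-bis[4-(benzyloxy)-2-(sulfooxy)-6-(triisopropylsilyloxy)phenyl]benzene
Conditions: SO3·pyridine (8 equiv), pyridine, 50 °C
Reagents that add atoms: sulfur trioxide–pyridine complex (26), O=S(=O)([O-])[n+]1ccccc1
Why: O-sulfation of phenols with SO3·pyridine, which can only reach the two C2' hydroxyls because every other oxygen of 25 is a silyl or benzyl ether inert to the complex.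

Step 8
Reactants: 27 1,3,5-tris(benzyloxy)-2,4-bis[4-(benzyloxy)-2-(sulfooxy)-6-(triisopropylsilyloxy)phenyl]benzene
Product: 28 1,3,5-tris(benzyloxy)-2,4-bis[4-(benzyloxy)-6-hydroxy-2-(sulfooxy)phenyl]benzene
Conditions: Bu4NF (3 equiv), AcOH (3 equiv), THF, 0 °C → rt
Reagents that add atoms: none
Why: fluoride-induced cleavage of aryl silyl ethers, buffered by acetic acid so that the electron-rich phenoxides are protonated at once, under which aryl sulfate monoester anions and benzyl ethers are stable.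

Step 9
Reactants: 28 1,3,5-tris(benzyloxy)-2,4-bis[4-(benzyloxy)-6-hydroxy-2-(sulfooxy)phenyl]benzene
Product: 29 2,4-bis[4,6-dihydroxy-2-(sulfooxy)phenyl]benzene-1,3,5-triol (CNP0320583.0)
Conditions: H2 (1 atm), Pd/C, MeOH–THF, rt; then Dowex 50WX8 (H+ form), H2O–MeOH, 0 °C, freeze-drying
Reagents that add atoms: none
Why: catalytic hydrogenolysis of five aryl benzyl ethers over Pd/C, to which aryl sulfate monoesters are inert, with a cold pass through acid resin to exchange the counter-cations for protons and give the hydrogen sulfate form.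

**Compound list**
1 | phloroglucinol (benzene-1,3,5-triol) | Oc1cc(O)cc(O)c1 | starting material
2 | N,N-dimethylformamide | CN(C)C=O | starting material
3 | 2,4-bis[(dimethyliminio)methyl]benzene-1,3,5-triol dichloride | C[N+](C)=Cc1c(O)cc(O)c(C=[N+](C)C)c1O.[Cl-].[Cl-] | intermediate
4 | 2,4,6-trihydroxybenzene-1,3-dicarbaldehyde | O=Cc1c(O)cc(O)c(C=O)c1O | intermediate
5 | benzyl bromide | BrCc1ccccc1 | starting material
6 | 2,4,6-tris(benzyloxy)benzene-1,3-dicarbaldehyde | O=Cc1c(OCc2ccccc2)cc(OCc2ccccc2)c(C=O)c1OCc1ccccc1 | intermediate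
7 | dimethyl (1-diazo-2-oxopropyl)phosphonate | CC(=O)C(=[N+]=[N-])P(=O)(OC)OC | starting material
8 | 1,3,5-tris(benzyloxy)-2,4-diethynylbenzene | C#Cc1c(OCc2ccccc2)cc(OCc2ccccc2)c(C#C)c1OCc1ccccc1 | intermediate
9 | tert-butyl hydroperoxide | CC(C)(C)OO | starting material
10 | triisopropylsilyl trifluoromethanesulfonate | CC(C)[Si](OS(=O)(=O)C(F)(F)F)(C(C)C)C(C)C | starting material
11 | dilithium bis(acetylide) of 8 | [Li]C#Cc1c(OCc2ccccc2)cc(OCc2ccccc2)c(C#C[Li])c1OCc1ccccc1 | intermediate
12 | dilithium bis(ynolate), 1,3,5-tris(benzyloxy)-2,4-bis(lithiooxyethynyl)benzene | [Li]OC#Cc1c(OCc2ccccc2)cc(OCc2ccccc2)c(C#CO[Li])c1OCc1ccccc1 | intermediate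
13 | 1,3,5-tris(benzyloxy)-2,4-bis[(triisopropylsilyloxy)ethynyl]benzene | c1c(OCc2ccccc2)c(C#CO[Si](C(C)C)(C(C)C)C(C)C)c(OCc2ccccc2)c(C#CO[Si](C(C)C)(C(C)C)C(C)C)c1OCc1ccccc1 | intermediate
14 | 3-ethoxycyclobut-2-en-1-one | CCOC1=CC(=O)C1 | starting material
15 | benzyl alcohol | OCc1ccccc1 | starting material
16 | 3-(benzyloxy)cyclobut-2-en-1-one | O=C1C=C(OCc2ccccc2)C1 | intermediate
17 | 3-(benzyloxy)buta-1,3-dien-1-one (vinylketene) | O=C=CC(=C)OCc1ccccc1 | intermediate
18 | 4-[1-(benzyloxy)ethenyl]-2-{2,4,6-tris(benzyloxy)-3-[(triisopropylsilyloxy)ethynyl]phenyl}-3-(triisopropylsilyloxy)cyclobut-2-en-1-one (racemic at C4) | c1c(OCc2ccccc2)c(C3=C(O[Si](C(C)C)(C(C)C)C(C)C)C(C(=C)OCc4ccccc4)C3=O)c(OCc2ccccc2)c(C#CO[Si](C(C)C)(C(C)C)C(C)C)c1OCc1ccccc1 | intermediate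
19 | 5-(benzyloxy)-2-{2,4,6-tris(benzyloxy)-3-[(triisopropylsilyloxy)ethynyl]phenyl}-3-(triisopropylsilyloxy)hexa-1,3,5-trien-1-one (dienylketene) | c1c(OCc2ccccc2)c(C(=C=O)C(O[Si](C(C)C)(C(C)C)C(C)C)=CC(=C)OCc3ccccc3)c(OCc2ccccc2)c(C#CO[Si](C(C)C)(C(C)C)C(C)C)c1OCc1ccccc1 | intermediate
20 | 5-(benzyloxy)-2-{2,4,6-tris(benzyloxy)-3-[(triisopropylsilyloxy)ethynyl]phenyl}-3-(triisopropylsilyloxy)cyclohexa-2,4-dien-1-one | c1c(OCc2ccccc2)c(C3=C(O[Si](C(C)C)(C(C)C)C(C)C)C=C(OCc4ccccc4)CC3=O)c(OCc2ccccc2)c(C#CO[Si](C(C)C)(C(C)C)C(C)C)c1OCc1ccccc1 | intermediate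
21 | 5-(benzyloxy)-2-{2,4,6-tris(benzyloxy)-3-[(triisopropylsilyloxy)ethynyl]phenyl}-3-(triisopropylsilyloxy)phenol (ring A complete, one alkyne arm left) | c1c(OCc2ccccc2)c(-c3c(O)cc(OCc4ccccc4)cc3O[Si](C(C)C)(C(C)C)C(C)C)c(OCc2ccccc2)c(C#CO[Si](C(C)C)(C(C)C)C(C)C)c1OCc1ccccc1 | intermediate
22 | 4-[1-(benzyloxy)ethenyl]-2-{2,4,6-tris(benzyloxy)-3-[4-(benzyloxy)-2-hydroxy-6-(triisopropylsilyloxy)phenyl]phenyl}-3-(triisopropylsilyloxy)cyclobut-2-en-1-one (racemic at C4) | c1c(OCc2ccccc2)c(-c3c(O)cc(OCc4ccccc4)cc3O[Si](C(C)C)(C(C)C)C(C)C)c(OCc2ccccc2)c(C3=C(O[Si](C(C)C)(C(C)C)C(C)C)C(C(=C)OCc4ccccc4)C3=O)c1OCc1ccccc1 | intermediate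
23 | 5-(benzyloxy)-2-{2,4,6-tris(benzyloxy)-3-[4-(benzyloxy)-2-hydroxy-6-(triisopropylsilyloxy)phenyl]phenyl}-3-(triisopropylsilyloxy)hexa-1,3,5-trien-1-one (dienylketene) | c1c(OCc2ccccc2)c(-c3c(O)cc(OCc4ccccc4)cc3O[Si](C(C)C)(C(C)C)C(C)C)c(OCc2ccccc2)c(C(=C=O)C(O[Si](C(C)C)(C(C)C)C(C)C)=CC(=C)OCc3ccccc3)c1OCc1ccccc1 | intermediate
24 | 5-(benzyloxy)-2-{2,4,6-tris(benzyloxy)-3-[4-(benzyloxy)-2-hydroxy-6-(triisopropylsilyloxy)phenyl]phenyl}-3-(triisopropylsilyloxy)cyclohexa-2,4-dien-1-one | c1c(OCc2ccccc2)c(-c3c(O)cc(OCc4ccccc4)cc3O[Si](C(C)C)(C(C)C)C(C)C)c(OCc2ccccc2)c(C3=C(O[Si](C(C)C)(C(C)C)C(C)C)C=C(OCc4ccccc4)CC3=O)c1OCc1ccccc1 | intermediate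
25 | 1,3,5-tris(benzyloxy)-2,4-bis[4-(benzyloxy)-2-hydroxy-6-(triisopropylsilyloxy)phenyl]benzene | c1c(OCc2ccccc2)c(-c2c(O)cc(OCc3ccccc3)cc2O[Si](C(C)C)(C(C)C)C(C)C)c(OCc2ccccc2)c(-c2c(O)cc(OCc3ccccc3)cc2O[Si](C(C)C)(C(C)C)C(C)C)c1OCc1ccccc1 | intermediate
26 | sulfur trioxide–pyridine complex | O=S(=O)([O-])[n+]1ccccc1 | starting material
27 | 1,3,5-tris(benzyloxy)-2,4-bis[4-(benzyloxy)-2-(sulfooxy)-6-(triisopropylsilyloxy)phenyl]benzene | c1c(OCc2ccccc2)c(-c2c(OS(=O)(=O)O)cc(OCc3ccccc3)cc2O[Si](C(C)C)(C(C)C)C(C)C)c(OCc2ccccc2)c(-c2c(OS(=O)(=O)O)cc(OCc3ccccc3)cc2O[Si](C(C)C)(C(C)C)C(C)C)c1OCc1ccccc1 | intermediate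
28 | 1,3,5-tris(benzyloxy)-2,4-bis[4-(benzyloxy)-6-hydroxy-2-(sulfooxy)phenyl]benzene | c1c(OCc2ccccc2)c(-c2c(OS(=O)(=O)O)cc(OCc3ccccc3)cc2O)c(OCc2ccccc2)c(-c2c(OS(=O)(=O)O)cc(OCc3ccccc3)cc2O)c1OCc1ccccc1 | intermediate
29 | 2,4-bis[4,6-dihydroxy-2-(sulfooxy)phenyl]benzene-1,3,5-triol (CNP0320583.0) | O=S(=O)(O)Oc1cc(O)cc(O)c1-c1c(O)cc(O)c(-c2c(O)cc(O)cc2OS(=O)(=O)O)c1O | target

**Step count and risks**
Total steps: 9. Longest linear sequence: 8 steps (steps 1–4 and 6–9 from phloroglucinol 1); step 5 is a one-step side branch that joins at step 6.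

Step 6 (most likely to fail). The donor-substituted cyclobutenone 16 may open more slowly than the silyl ynol ether arms of 13 decompose at the temperature needed. The second cycloaddition may stall through crowding beside the first new ring. The new phenols may be acylated by vinylketene 17. A first adjustment would be photochemical ring opening of 16 at room temperature. The fallback builds the two aryl–aryl bonds by cross-coupling instead; it sets out from 1 and 5 and comes back to the route at 29. Phloroglucinol 1 would be O-benzylated with 5 (K2CO3, DMF) to 1,3,5-tris(benzyloxy)benzene F1 and iodinated twice with N-iodosuccinimide to 1,3,5-tris(benzyloxy)-2,4-diiodobenzene F2. Purchased 3,5-bis(benzyloxy)phenol F3 would be protected with chloromethyl methyl ether and i-Pr2NEt as 1,3-bis(benzyloxy)-5-(methoxymethoxy)benzene F4. F4 would be lithiated with n-BuLi at the position between the acetal oxygen and a benzyloxy group and quenched with B(OMe)3 to give [2,4-bis(benzyloxy)-6-(methoxymethoxy)phenyl]boronic acid F5. Twofold Suzuki–Miyaura coupling of F2 with F5 (Pd(OAc)2, 2-dicyclohexylphosphino-2',6'-dimethoxybiphenyl, K3PO4, PhMe–H2O, 100 °C) would give 1,3,5-tris(benzyloxy)-2,4-bis[2,4-bis(benzyloxy)-6-(methoxymethoxy)phenyl]benzene F6. HCl in MeOH–THF would remove both acetals to give 1,3,5-tris(benzyloxy)-2,4-bis[2,4-bis(benzyloxy)-6-hydroxyphenyl]benzene F7, which again has one free hydroxyl per outer ring. Sulfation with 26 would give 1,3,5-tris(benzyloxy)-2,4-bis[2,4-bis(benzyloxy)-6-(sulfooxy)phenyl]benzene F8, and hydrogenolysis of its seven benzyl ethers over Pd/C with the same acid-resin finish would give 29.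

Step 4. Oxygen transfer from the lithium peroxide to two acetylides on one electron-rich ring may stop after the first arm, and part of the ynolate may silylate on carbon to give a silylketene. The fallback reaches the ynolate without a terminal alkyne or a peroxide; it sets out from 6 and comes back at 12. Dialdehyde 6 would be treated with LiCHBr2 (CH2Br2, LiN(i-Pr)2, THF, −78 °C) to give 1,1'-[2,4,6-tris(benzyloxy)-1,3-phenylene]bis(2,2-dibromoethan-1-ol) F9 as a diastereomer mixture. Oxidation with Dess–Martin periodinane would give 1,1'-[2,4,6-tris(benzyloxy)-1,3-phenylene]bis(2,2-dibromoethan-1-one) F10. Enolisation of F10 with LiN(SiMe3)2 and bromine–lithium exchange with n-BuLi (−78 → 0 °C) would trigger the carbenoid rearrangement of the Kowalski homologation with aryl migration, giving the dilithium bis(ynolate) 12, which is silylated with 10 as in step 4 to give 13.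

Step 5. Benzyl alcohol may add to the carbonyl group and cleave the strained ring to a butenoate ester, or adventitious water may hydrolyse the enol ether, faster than the alkoxy exchange proceeds. The fallback separates hydrolysis from O-alkylation; it sets out from 14 and comes back at 16. Compound 14 would be hydrolysed with dilute aqueous HCl to cyclobutane-1,3-dione F11, which exists largely as its acidic enol, and the enol oxygen would be alkylated with 5 and Ag2O in CH2Cl2 to give 16.

**Further compounds**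
F1 | step 6 | 1,3,5-tris(benzyloxy)benzene | c1c(OCc2ccccc2)cc(OCc2ccccc2)cc1OCc1ccccc1
F2 | step 6 | 1,3,5-tris(benzyloxy)-2,4-diiodobenzene | Ic1c(OCc2ccccc2)cc(OCc2ccccc2)c(I)c1OCc1ccccc1
F3 | step 6 | 3,5-bis(benzyloxy)phenol (purchased) | Oc1cc(OCc2ccccc2)cc(OCc2ccccc2)c1
F4 | step 6 | 1,3-bis(benzyloxy)-5-(methoxymethoxy)benzene | COCOc1cc(OCc2ccccc2)cc(OCc2ccccc2)c1
F5 | step 6 | [2,4-bis(benzyloxy)-6-(methoxymethoxy)phenyl]boronic acid | COCOc1cc(OCc2ccccc2)cc(OCc2ccccc2)c1B(O)O
F6 | step 6 | 1,3,5-tris(benzyloxy)-2,4-bis[2,4-bis(benzyloxy)-6-(methoxymethoxy)phenyl]benzene | c1c(OCc2ccccc2)c(-c2c(OCOC)cc(OCc3ccccc3)cc2OCc2ccccc2)c(OCc2ccccc2)c(-c2c(OCOC)cc(OCc3ccccc3)cc2OCc2ccccc2)c1OCc1ccccc1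
F7 | step 6 | 1,3,5-tris(benzyloxy)-2,4-bis[2,4-bis(benzyloxy)-6-hydroxyphenyl]benzene | c1c(OCc2ccccc2)c(-c2c(O)cc(OCc3ccccc3)cc2OCc2ccccc2)c(OCc2ccccc2)c(-c2c(O)cc(OCc3ccccc3)cc2OCc2ccccc2)c1OCc1ccccc1
F8 | step 6 | 1,3,5-tris(benzyloxy)-2,4-bis[2,4-bis(benzyloxy)-6-(sulfooxy)phenyl]benzene | c1c(OCc2ccccc2)c(-c2c(OS(=O)(=O)O)cc(OCc3ccccc3)cc2OCc2ccccc2)c(OCc2ccccc2)c(-c2c(OS(=O)(=O)O)cc(OCc3ccccc3)cc2OCc2ccccc2)c1OCc1ccccc1
F9 | step 4 | 1,1'-[2,4,6-tris(benzyloxy)-1,3-phenylene]bis(2,2-dibromoethan-1-ol) (diastereomer mixture) | OC(C(Br)Br)c1c(OCc2ccccc2)cc(OCc2ccccc2)c(C(O)C(Br)Br)c1OCc1ccccc1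
F10 | step 4 | 1,1'-[2,4,6-tris(benzyloxy)-1,3-phenylene]bis(2,2-dibromoethan-1-one) | O=C(C(Br)Br)c1c(OCc2ccccc2)cc(OCc2ccccc2)c(C(=O)C(Br)Br)c1OCc1ccccc1
F11 | step 5 | cyclobutane-1,3-dione | O=C1CC(=O)C1
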